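## Structural features

The target is a tricyclic spiro compound. A 1,2,3-trimethoxybenzene (ring A: C1–C4, C4a, C9a) is fused to a seven-membered carbocycle (ring B: C4a, C5–C9, C9a), and C5 of ring B is the spiro atom of a 2,6-dimethoxycyclohexa-2,5-dienone (ring C). Ring B carries three contiguous stereocentres: C7 (methyl, R), C8 (methyl, S) and the benzylic C9 (benzoate, R). The two methyl groups are trans on the ring, and the C9 oxygen is trans to the C8 methyl. C5 is quaternary but not stereogenic, because the two arms of ring C are identical. The fragile groups are the cross-conjugated dienone with its two enol ethers (acid hydrolysis, dienone–phenol rearrangement, conjugate addition) and the benzylic benzoate on an electron-rich arene (ionisation, elimination, cleavage by hydride or strong base). The real difficulty is the congested spiro carbon C5, bonded to the fully substituted arene carbon C4a beside the C4 methoxy group, together with three contiguous stereocentres on a flexible ring. The key step exploits the substitution of ring A: one hydrogen (C1), three contiguous oxygens (C2, C3, C4) and two carbons (C4a, C9a) shared with ring B. This is the pattern a 4-alkenyl-2,3-dimethoxycyclobutenone gives on benzannulation when the alkene is the C9a=C4a bond of a preformed ring B.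

## Logic of the disconnections

**31 ⇒ 30 ⇒ 29.** The C9–O acyl bond and then the O–Si bond are cut last. The benzoate would not survive the hydride reduction of step 17 or the basic steps before it, whereas a bulky silyl ether does. The gain is that the C9 oxygen travels as one inert group from step 5 onward. The demand is that desilylation and acylation of 30 proceed without ionising the benzylic carbon or adding its hydroxyl to the dienone.

**29 ⇒ 27 + 28.** Both C=C bonds of ring C are cut in the retro-aldol-condensation sense. Ring C is symmetric, so its five non-spiro carbons map onto a symmetrical three-carbon ketone (28) and two formyl carbons on C5. The gain is that ring C and all its oxygens disappear in one operation. The demand is that a twofold aldol condensation at a crowded, non-enolisable dialdehyde is faster than loss of a formyl group.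

**27 ⇒ 26 ⇒ 25 ⇒ 24.** The formyl C–H bonds are traced back to ester C–O bonds, and the C4 O–CH3 bond to a phenol. Esters are what a malonate delivers and they are inert in the key step; the C4 oxygen is born as a phenol. The gain is that C5 becomes the carbon of a dialkylated malonate. The demands are complete reduction of two neopentyl esters, an oxidation of 26 free of base (a half-oxidised stage could lose formaldehyde), and methylation of a hindered phenol.

**24 ⇒ 17 + 20 (key).** C1–C9a and C4–C4a are cut, which removes ring A entirely. The four carbons C1–C4 with their oxygens are the four carbons of a squarate-derived cyclobutenone, so no arene substitution chemistry is needed. The gain is that a pentasubstituted arene is traded for a cycloheptenylstannane and a four-membered ring. The demand is that a hindered alkenylstannane transmetalates and that the coupled cyclobutenone opens and cyclises without disturbing esters, silyl ether or stereocentres.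

**20 ⇒ 19 ⇒ 18.** The C–Cl bond is traced to C–OH and that to a carbonyl of 18. The gain is a two-step access to the electrophile from a commercial squarate. The demand is mono-reduction of one carbonyl and a chloride that ends on the carbon bearing hydrogen.

**17 ⇒ 16 ⇒ 14.** The C9a–Sn bond is traced to an enol triflate C–O bond and that to the C9a ketone. A ketone is the simplest handle from which the C9a=C4a alkene can be placed. The demand is enolisation towards C4a only, since enolisation towards C9 would also erase that stereocentre.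

**14 ⇒ 13.** The C5–C4a bond is cut to a malonate carbanion and a bromomethyl ketone. The gain is an acyclic chain that holds all three stereocentres. The demand is that seven-membered ring closure beats intermolecular alkylation and attack at the carbonyl.

**13 ⇒ 12 ⇒ 10 + 11.** The bromoketone is traced to a 1-ethoxyvinyl group, and the C5–C6 bond is cut to 11 and a primary sulfonate. The acidic malonate C–H is thereby introduced only after the organolithium step, which it could not survive. The demand is that the enol ether is carried through non-acidic steps only.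

**10 ⇒ 9 ⇒ 8 ⇒ 7.** These are O–S and O–Si changes. C9 is carried as a triisopropylsilyl ether so that the primary tert-butyldimethylsilyl ether at C6 can be removed selectively. The demand is clean discrimination of the two silyl ethers by fluoride.

**7 ⇒ 4 + 5 (through 6).** The C9–C9a bond is cut to an aldehyde and a lithiated enol ether, which supplies C9a and C4a at the ketone oxidation level. The gain is a two-carbon unit from a bulk chemical. The demand is Felkin–Anh facial control by the C8 methyl group.

**4 ⇒ 3 ⇒ 2 ⇒ 1.** The C6/C9 oxidation levels are adjusted back to a C2-symmetric diacid. C7 and C8 are bought as the trans (S,S) acid; the symmetry makes monoprotection of 2 free of regiochemistry. The demand is only that C8 is not epimerised at the aldehyde stage.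

## Other disconnections considered

**Alternative 1:** The cut runs through C8–C9 and C5–C6. It leaves the biaryl phenol aldehyde A2, in which rings A and C are both still aromatic, and the four-carbon allylboronate A3, which also carries an allylic carbonate.
- **Forward step.** A chiral 3,3'-diaryl-1,1'-binaphthyl-2,2'-diyl hydrogen phosphate would catalyse allylboration of the aldehyde of A2 by A3 through a closed chair transition state (C8–C9, two stereocentres). Pd(PPh3)4 in the same flask would ionise the carbonate to an allyl complex of divalent palladium. The para carbon of the phenolate would attack it (C5–C6), closing ring B, creating the spiro centre and dearomatising ring C to give A1.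
- **In its favour.** Two C–C bonds, ring B, the spiro centre and the dienone arise in one flask; both six-membered rings are bought as arenes; C8 and C9 are under catalyst control.
- **Against it here.** The closed transition state gives the C9 hydroxyl cis to the C8 methyl, the epimer of what 31 needs. A Mitsunobu-type inversion at a hindered, easily ionised benzylic carbinol must follow (it could install the benzoate directly). C7 is still an exocyclic alkene and must be hydrogenated to the 7,8-trans isomer in the presence of the dienone. C- versus O-allylation of the phenolate in a seven-membered closure is a further selectivity to win.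
- **Comparison.** On structure the alternative is the better plan, since it needs no de novo synthesis of ring A or ring C. On mechanism both rest on established palladium chemistry; the chosen plan takes C7 and C8 from 1 and sets C9 directly in the correct sense, where the alternative needs an inversion and a late hydrogenation. On step economy the alternative is clearly better (under ten steps against nineteen in the longest line).

**Alternative 2:** The cut runs through C8–C9 and C6–C7. Ring B is seen as the indanone A5 into whose acyl–CH2 bond the alkyne A6 is inserted.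
- **Forward step.** [Rh(C2H4)2Cl]2 with an N-heterocyclic carbene and 2-amino-3-picoline would form a transient ketimine, add the C9–C6 bond oxidatively to monovalent rhodium, insert A6 and eliminate reductively to the benzocycloheptenone A4.
- **In its favour.** Ring A is bought; A5 is a few steps from a trimethoxyarene; the seven-membered ring and both methyl-bearing carbons arrive in one catalytic, tin-free step.
- **Against it here.** A4 has no stereocentre. C7, C8 and C9 must all be created afterwards from a tetrasubstituted enone: hydrogenation adds syn and would give the cis-dimethyl isomer, so epimerisation at C8 and a separate source of absolute configuration are needed. The bond to be activated also lies next to the quaternary diester carbon.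
- **Comparison.** On structure it is better for ring A and only equal for ring C: it needs the same diester-to-dienone sequence as 25 → 29 and therefore shares the least certain step of the chosen plan. On mechanism the C–C activation is more direct than coupling plus electrocyclisation, but it yields a flat intermediate, whereas the chosen plan brings C7–C9 in before any ring is closed. On step economy it is better up to the bicyclic diester; part of that saving would be spent on stereochemical repair.

**Alternative 3:** The only skeletal cut is C8–C9. Ring C and the spiro centre already exist in the achiral dienone A8, which O-allylation of A2 and a para-Claisen-type shift would supply.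
- **Forward step.** [Rh(cod)2]BF4 with a chiral bisphosphine would add the aldehyde C–H oxidatively to monovalent rhodium, insert the (E)-trisubstituted alkene in a syn fashion and eliminate reductively. This closes ring B as the C9 ketone A7 and sets C7 and C8 together as the trans pair. Reduction of the ketone would then lead to 30.
- **In its favour.** It is the shortest plan; ring C comes from robust phenol dearomatisation and not from a twofold aldol; both methyl stereocentres come from one enantioselective catalytic step.
- **Against it here.** Hydroacylation to a seven-membered ring across a trisubstituted alkene, without a coordinating group to hold the acyl rhodium hydride, competes with decarbonylation. The aryl ketone of A7 must then be reduced in the presence of the dienone carbonyl and with the 8,9-trans sense.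
- **Comparison.** On structure and step economy the alternative is better. On mechanism the chosen plan closes ring B by an SN2 reaction at a bromoketone and sets C9 on an open chain, both more predictable than the hydroacylation and the late ketone reduction. The two plans are equal in ending with acylation of the same hindered alcohol 30, and the alternative must carry the dienone through two reductive steps whereas the chosen plan forms it late.

Key step: step 15

Assumption: the resolved trans acid is taken as purchasable in its (2S,3S) form (the racemic trans acid would first need a classical resolution); ring atoms are numbered as in benzo[7]annulene (C1–C4, C4a, C5–C9, C9a).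

## Route

Step 1
Reactants: 1 (2S,3S)-2,3-dimethylbutanedioic acid
Product: 2 (2S,3S)-2,3-dimethylbutane-1,4-diol
Conditions: LiAlH4, THF, 0 °C → reflux
Reagents that add atoms: none
Why: Hydride reduction of both carboxyl groups; the carboxylate α-carbons are not enolised, so the trans (S,S) pair that becomes C7 and C8 is carried into the C2-symmetric diol.

Step 2
Reactants: 2 (2S,3S)-2,3-dimethylbutane-1,4-diol
Product: 3 (2S,3S)-4-[(tert-butyldimethylsilyl)oxy]-2,3-dimethylbutan-1-ol
Conditions: NaH (1.0 equiv), THF, rt; then TBSCl (1.0 equiv)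
Reagents that add atoms: tert-butyldimethylsilyl chloride, CC(C)(C)[Si](C)(C)Cl
Why: Monosilylation through the sparingly soluble monosodium alkoxide; the two hydroxyls are homotopic, so only one monoether exists and the diol is desymmetrised without a regiochemical question.

Step 3
Reactants: 3 (2S,3S)-4-[(tert-butyldimethylsilyl)oxy]-2,3-dimethylbutan-1-ol
Product: 4 (2S,3S)-4-[(tert-butyldimethylsilyl)oxy]-2,3-dimethylbutanal
Conditions: Dess–Martin periodinane, NaHCO3, CH2Cl2, 0 °C → rt
Reagents that add atoms: none
Why: Dess–Martin oxidation of the primary alcohol under buffered, base-free conditions, so the α-stereocentre (future C8) should not epimerise; the aldehyde is used at once.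

Step 4
Reactants: 4 (2S,3S)-4-[(tert-butyldimethylsilyl)oxy]-2,3-dimethylbutanal; 5 ethyl vinyl ether
Product: 7 (3R,4S,5S)-6-[(tert-butyldimethylsilyl)oxy]-2-ethoxy-4,5-dimethylhex-1-en-3-ol, via 1-ethoxyvinyllithium 6 (not isolated)
Conditions: 5, t-BuLi, THF, −78 → 0 °C; then 4, −78 °C
Reagents that add atoms: none
Why: α-Lithiation of the enol ether gives an acyl-anion equivalent that adds to the aldehyde; Felkin–Anh addition (nucleophile anti to the C7 branch, passing the C8 hydrogen) should place the new hydroxyl syn to the C8 methyl in the extended chain, which is the 9R configuration, and the minor epimer is removed by chromatography.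

Step 5
Reactants: 7 (3R,4S,5S)-6-[(tert-butyldimethylsilyl)oxy]-2-ethoxy-4,5-dimethylhex-1-en-3-ol
Product: 8 (3R,4S,5S)-6-[(tert-butyldimethylsilyl)oxy]-2-ethoxy-4,5-dimethyl-3-[(triisopropylsilyl)oxy]hex-1-ene
Conditions: TIPSOTf, 2,6-lutidine, CH2Cl2, −78 → 0 °C
Reagents that add atoms: triisopropylsilyl trifluoromethanesulfonate, CC(C)[Si](OS(=O)(=O)C(F)(F)F)(C(C)C)C(C)C
Why: Silyl triflate silylation of a hindered secondary alcohol with excess hindered base, which keeps the medium non-acidic for the enol ether; the triisopropylsilyl group is chosen to be orthogonal to the primary silyl ether and bulky next to C9.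

Step 6
Reactants: 8 (3R,4S,5S)-6-[(tert-butyldimethylsilyl)oxy]-2-ethoxy-4,5-dimethyl-3-[(triisopropylsilyl)oxy]hex-1-ene
Product: 9 (2S,3S,4R)-5-ethoxy-2,3-dimethyl-4-[(triisopropylsilyl)oxy]hex-5-en-1-ol
Conditions: TBAF (1.1 equiv), THF, 0 °C
Reagents that add atoms: none
Why: Fluoride cleaves the unhindered primary tert-butyldimethylsilyl ether much faster than the secondary triisopropylsilyl ether, and the basic medium leaves the acid-labile enol ether intact.

Step 7
Reactants: 9 (2S,3S,4R)-5-ethoxy-2,3-dimethyl-4-[(triisopropylsilyl)oxy]hex-5-en-1-ol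
Product: 10 (2S,3S,4R)-5-ethoxy-2,3-dimethyl-4-[(triisopropylsilyl)oxy]hex-5-en-1-yl methanesulfonate
Conditions: MsCl, Et3N, CH2Cl2, 0 °C
Reagents that add atoms: methanesulfonyl chloride, CS(=O)(=O)Cl
Why: Standard sulfonylation of a primary alcohol under basic conditions; it avoids free iodine or acid, either of which could attack the enol ether.

Step 8
Reactants: 10 (2S,3S,4R)-5-ethoxy-2,3-dimethyl-4-[(triisopropylsilyl)oxy]hex-5-en-1-yl methanesulfonate; 11 dimethyl malonate
Product: 12 dimethyl 2-[(2R,3S,4R)-5-ethoxy-2,3-dimethyl-4-[(triisopropylsilyl)oxy]hex-5-en-1-yl]propanedioate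
Conditions: 11 (3 equiv), NaH, NaI (cat.), DMF, 60 °C
Reagents that add atoms: none
Why: Malonic ester alkylation (SN2, with in situ iodide exchange) at the β-branched primary carbon forms C5–C6; excess malonate suppresses dialkylation, and the acidic malonate C–H enters only now, after the organolithium step.

Step 9
Reactants: 12 dimethyl 2-[(2R,3S,4R)-5-ethoxy-2,3-dimethyl-4-[(triisopropylsilyl)oxy]hex-5-en-1-yl]propanedioate
Product: 13 dimethyl 2-[(2R,3S,4R)-6-bromo-2,3-dimethyl-5-oxo-4-[(triisopropylsilyl)oxy]hexyl]propanedioate
Conditions: N-bromosuccinimide, NaHCO3, THF/H2O, 0 °C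
Reagents that add atoms: N-bromosuccinimide, BrN1C(=O)CCC1=O; water, O
Why: Electrophilic bromination of the electron-rich enol ether gives an oxocarbenium ion that water captures; loss of ethanol leaves the bromomethyl ketone, and the malonate C–H is not brominated under these neutral conditions.

Step 10
Reactants: 13 dimethyl 2-[(2R,3S,4R)-6-bromo-2,3-dimethyl-5-oxo-4-[(triisopropylsilyl)oxy]hexyl]propanedioate
Product: 14 dimethyl (4R,5S,6R)-5,6-dimethyl-3-oxo-4-[(triisopropylsilyl)oxy]cycloheptane-1,1-dicarboxylate
Conditions: Cs2CO3, MeCN, high dilution, 0 °C → rt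
Reagents that add atoms: none
Why: Intramolecular malonate alkylation (7-exo-tet) at the activated α-bromoketone forms C5–C4a and the quaternary carbon; SN2 at an α-halo ketone is fast, whereas addition of the malonate to the ketone is reversible and congested, and a mild carbonate base limits enolisation at C9.

Step 11
Reactants: 14 dimethyl (4R,5S,6R)-5,6-dimethyl-3-oxo-4-[(triisopropylsilyl)oxy]cycloheptane-1,1-dicarboxylate
Product: 16 dimethyl (4R,5S,6R)-5,6-dimethyl-3-{[(trifluoromethyl)sulfonyl]oxy}-4-[(triisopropylsilyl)oxy]cyclohept-2-ene-1,1-dicarboxylate, via potassium enolate 15 (not isolated)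
Conditions: KN(SiMe3)2, THF, −78 °C; then PhNTf2, −78 → 0 °C
Reagents that add atoms: N-phenylbis(trifluoromethanesulfonimide), O=S(=O)(N(c1ccccc1)S(=O)(=O)C(F)(F)F)C(F)(F)F
Why: Kinetic deprotonation should occur at the C4a methylene and not at C9, whose hydrogen is shielded by the triisopropylsilyloxy group and sits on an oxygen-bearing carbon; O-triflation of the enolate then fixes the C9a=C4a alkene, and the low temperature prevents enolate equilibration, so C9 is not epimerised.

Step 12
Reactants: 16 dimethyl (4R,5S,6R)-5,6-dimethyl-3-{[(trifluoromethyl)sulfonyl]oxy}-4-[(triisopropylsilyl)oxy]cyclohept-2-ene-1,1-dicarboxylate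
Product: 17 dimethyl (4R,5S,6R)-5,6-dimethyl-4-[(triisopropylsilyl)oxy]-3-(trimethylstannyl)cyclohept-2-ene-1,1-dicarboxylate
Conditions: Me3SnSnMe3, Pd(PPh3)4 (cat.), LiCl, THF, 65 °C
Reagents that add atoms: hexamethylditin, C[Sn](C)(C)[Sn](C)(C)C
Why: Palladium-catalysed stannylation of an enol triflate (oxidative addition, transmetalation with the Sn–Sn bond, reductive elimination) with chloride assistance; the trimethylstannyl group is chosen because it transmetalates more readily from a hindered alkenyl carbon.

Step 13
Reactants: 18 dimethyl squarate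
Product: 19 4-hydroxy-2,3-dimethoxycyclobut-2-en-1-one
Conditions: LiAlH(OtBu)3, THF, −78 → −20 °C
Reagents that add atoms: none
Why: 1,2-Reduction of one carbonyl of the dione by a bulky, mild hydride; the remaining carbonyl is a vinylogous ester and resists further reduction at low temperature.

Step 14
Reactants: 19 4-hydroxy-2,3-dimethoxycyclobut-2-en-1-one
Product: 20 4-chloro-2,3-dimethoxycyclobut-2-en-1-one
Conditions: (COCl)2, DMF (cat.), CH2Cl2, 0 °C
Reagents that add atoms: oxalyl chloride, ClC(=O)C(=O)Cl
Why: Chlorodehydroxylation of an allylic alcohol through chloroiminium (Vilsmeier-type) activation; chloride should settle on the hydrogen-bearing carbon, because that allylic isomer keeps the conjugated vinylogous ester.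

Step 15
Reactants: 17 dimethyl (4R,5S,6R)-5,6-dimethyl-4-[(triisopropylsilyl)oxy]-3-(trimethylstannyl)cyclohept-2-ene-1,1-dicarboxylate; 20 4-chloro-2,3-dimethoxycyclobut-2-en-1-one
Product: 24 dimethyl (7R,8S,9R)-4-hydroxy-2,3-dimethoxy-7,8-dimethyl-9-[(triisopropylsilyl)oxy]-6,7,8,9-tetrahydro-5H-benzo[7]annulene-5,5-dicarboxylate, via alkenylcyclobutenone 21 (not isolated), via dienylketene 22 (not isolated), via cyclohexadienone 23 (not isolated)
Conditions: 20 (1.2 equiv), Pd2(dba)3 (cat.), tri(2-furyl)phosphine, dioxane, 50 °C; then 100 °C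
Reagents that add atoms: none
Why: Oxidative addition of zerovalent palladium to the allylic C–Cl bond of 20 gives an allyl-type complex of divalent palladium; transmetalation with the alkenylstannane 17 (eased by the weakly donating furylphosphine) and reductive elimination at the CH terminus join C1 to C9a and give 21, a Stille coupling. At 100 °C 21 opens in a four-electron conrotatory process to the dienylketene 22; the opening is reversible, so material that opens with the cycloheptenyl group outward returns and drains through the inward isomer. Six-electron disrotatory electrocyclisation of 22 joins the ketene carbon to C4a and closes ring A (six-membered, all-carbon, thermally allowed) as 23, which tautomerises irreversibly to the phenol 24. The closest known reaction type is the palladium-catalysed coupling of 4-chlorocyclobutenones with alkenyl- and arylstannanes followed by thermal rearrangement to phenols. No lasting stereocentre is formed: the sp3 carbons of 21 and 23 are lost on aromatisation, and C7, C8 and C9 are untouched under these neutral conditions. The step needs site selectivity within the allyl complex, which the substrate secures because the CH terminus is the less hindered one and leads to the conjugated vinylogous ester; it also needs a single mode of ring fusion, which connectivity fixes, since the tin-bearing carbon becomes C9a and only C4a can receive the ketene carbon. The atom mapping puts the lone hydrogen on C1 (the former C–Cl carbon), the methoxy groups on C2 and C3 and the new hydroxyl on C4, so ring A needs no later substitution chemistry.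

Step 16
Reactants: 24 dimethyl (7R,8S,9R)-4-hydroxy-2,3-dimethoxy-7,8-dimethyl-9-[(triisopropylsilyl)oxy]-6,7,8,9-tetrahydro-5H-benzo[7]annulene-5,5-dicarboxylate
Product: 25 dimethyl (7R,8S,9R)-2,3,4-trimethoxy-7,8-dimethyl-9-[(triisopropylsilyl)oxy]-6,7,8,9-tetrahydro-5H-benzo[7]annulene-5,5-dicarboxylate
Conditions: MeI, K2CO3, DMF/MeOH (10:1), 40 °C
Reagents that add atoms: iodomethane, CI
Why: Williamson O-methylation of the phenoxide; any lactonisation of the phenol onto a neighbouring ester is reversed by methanolysis under the same conditions, so the material should funnel to the methyl ether.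

Step 17
Reactants: 25 dimethyl (7R,8S,9R)-2,3,4-trimethoxy-7,8-dimethyl-9-[(triisopropylsilyl)oxy]-6,7,8,9-tetrahydro-5H-benzo[7]annulene-5,5-dicarboxylate
Product: 26 [(7R,8S,9R)-2,3,4-trimethoxy-7,8-dimethyl-9-[(triisopropylsilyl)oxy]-6,7,8,9-tetrahydro-5H-benzo[7]annulene-5,5-diyl]dimethanol
Conditions: LiAlH4, THF, 0 → 50 °C
Reagents that add atoms: none
Why: Hydride reduction of both hindered esters to the 1,3-diol; the silyl ether and aryl methyl ethers are inert, and no benzoate is yet present.

Step 18
Reactants: 26 [(7R,8S,9R)-2,3,4-trimethoxy-7,8-dimethyl-9-[(triisopropylsilyl)oxy]-6,7,8,9-tetrahydro-5H-benzo[7]annulene-5,5-diyl]dimethanol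
Product: 27 (7R,8S,9R)-2,3,4-trimethoxy-7,8-dimethyl-9-[(triisopropylsilyl)oxy]-6,7,8,9-tetrahydro-5H-benzo[7]annulene-5,5-dicarbaldehyde
Conditions: Dess–Martin periodinane (2.5 equiv), NaHCO3, CH2Cl2, rt
Reagents that add atoms: none
Why: Twofold Dess–Martin oxidation without amine base, so the half-oxidised β-hydroxy aldehyde cannot lose formaldehyde by retro-aldol cleavage; the dialdehyde has no α-hydrogen and is used directly.

Step 19
Reactants: 27 (7R,8S,9R)-2,3,4-trimethoxy-7,8-dimethyl-9-[(triisopropylsilyl)oxy]-6,7,8,9-tetrahydro-5H-benzo[7]annulene-5,5-dicarbaldehyde; 28 1,3-dimethoxypropan-2-one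
Product: 29 (7R,8S,9R)-2,3,3',4,5'-pentamethoxy-7,8-dimethyl-9-[(triisopropylsilyl)oxy]-6,7,8,9-tetrahydrospiro[benzo[7]annulene-5,1'-cyclohexa[2,5]dien]-4'-one
Conditions: 28 (1.5 equiv), KOtBu (cat.), t-BuOH/THF, 4 Å molecular sieves, 0 °C → rt
Reagents that add atoms: none
Why: Proposed new method: each methoxy-bearing α-carbon of 28 adds as its enolate to one formyl group of 27, the second addition being a six-membered intramolecular aldol closure at the sp3 stage, and two E1cB dehydrations then give the cross-conjugated dienone, whose formation should pull the reversible aldol steps forward, while a hindered, weakly nucleophilic base is chosen so that attack at a formyl carbon (deformylation) stays slower than enolate formation; the closest known reaction type is the twofold Claisen–Schmidt cyclocondensation of 1,2- and 1,4-dicarbonyl compounds with ketones of the CH2–CO–CH2 type to cyclopentadienones and benzotropones, together with the condensation of nitromalonaldehyde with ketones to 4-nitrophenols.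

Step 20
Reactants: 29 (7R,8S,9R)-2,3,3',4,5'-pentamethoxy-7,8-dimethyl-9-[(triisopropylsilyl)oxy]-6,7,8,9-tetrahydrospiro[benzo[7]annulene-5,1'-cyclohexa[2,5]dien]-4'-one
Product: 30 (7R,8S,9R)-9-hydroxy-2,3,3',4,5'-pentamethoxy-7,8-dimethyl-6,7,8,9-tetrahydrospiro[benzo[7]annulene-5,1'-cyclohexa[2,5]dien]-4'-one
Conditions: TBAF, AcOH (1:1), THF, rt
Reagents that add atoms: none
Why: Fluoride-induced cleavage of the secondary silyl ether; buffering with acetic acid keeps the medium close to neutral, so neither acid-promoted ionisation at C9 nor base-promoted addition of the new alkoxide to the dienone is favoured.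

Step 21
Reactants: 30 (7R,8S,9R)-9-hydroxy-2,3,3',4,5'-pentamethoxy-7,8-dimethyl-6,7,8,9-tetrahydrospiro[benzo[7]annulene-5,1'-cyclohexa[2,5]dien]-4'-one
Product: 31 (7R,8S,9R)-2,3,3',4,5'-pentamethoxy-7,8-dimethyl-4'-oxo-6,7,8,9-tetrahydrospiro[benzo[7]annulene-5,1'-cyclohexa[2,5]dien]-9-yl benzoate
Conditions: BzCl, pyridine, DMAP (cat.), CH2Cl2, 0 °C → rt
Reagents that add atoms: benzoyl chloride, O=C(Cl)c1ccccc1
Why: Nucleophile-catalysed acylation of the secondary alcohol with retention at C9 (the C–O bond is not broken), which completes the target.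

## Compound list

1 | (2S,3S)-2,3-dimethylbutanedioic acid | OC(=O)[C@@H](C)[C@H](C)C(=O)O | starting material
2 | (2S,3S)-2,3-dimethylbutane-1,4-diol | OC[C@@H](C)[C@H](C)CO | intermediate
3 | (2S,3S)-4-[(tert-butyldimethylsilyl)oxy]-2,3-dimethylbutan-1-ol | CC(C)(C)[Si](C)(C)OC[C@@H](C)[C@H](C)CO | intermediate
4 | (2S,3S)-4-[(tert-butyldimethylsilyl)oxy]-2,3-dimethylbutanal | CC(C)(C)[Si](C)(C)OC[C@@H](C)[C@H](C)C=O | intermediate
5 | ethyl vinyl ether | C=COCC | starting material
6 | 1-ethoxyvinyllithium | [Li]C(=C)OCC | intermediate (not isolated)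
7 | (3R,4S,5S)-6-[(tert-butyldimethylsilyl)oxy]-2-ethoxy-4,5-dimethylhex-1-en-3-ol | CC(C)(C)[Si](C)(C)OC[C@@H](C)[C@H](C)[C@@H](O)C(=C)OCC | intermediate
8 | (3R,4S,5S)-6-[(tert-butyldimethylsilyl)oxy]-2-ethoxy-4,5-dimethyl-3-[(triisopropylsilyl)oxy]hex-1-ene | CC(C)(C)[Si](C)(C)OC[C@@H](C)[C@H](C)[C@@H](O[Si](C(C)C)(C(C)C)C(C)C)C(=C)OCC | intermediate
9 | (2S,3S,4R)-5-ethoxy-2,3-dimethyl-4-[(triisopropylsilyl)oxy]hex-5-en-1-ol | OC[C@@H](C)[C@H](C)[C@@H](O[Si](C(C)C)(C(C)C)C(C)C)C(=C)OCC | intermediate
10 | (2S,3S,4R)-5-ethoxy-2,3-dimethyl-4-[(triisopropylsilyl)oxy]hex-5-en-1-yl methanesulfonate | CS(=O)(=O)OC[C@@H](C)[C@H](C)[C@@H](O[Si](C(C)C)(C(C)C)C(C)C)C(=C)OCC | intermediate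
11 | dimethyl malonate | COC(=O)CC(=O)OC | starting material
12 | dimethyl 2-[(2R,3S,4R)-5-ethoxy-2,3-dimethyl-4-[(triisopropylsilyl)oxy]hex-5-en-1-yl]propanedioate | COC(=O)C(C(=O)OC)C[C@@H](C)[C@H](C)[C@@H](O[Si](C(C)C)(C(C)C)C(C)C)C(=C)OCC | intermediate
13 | dimethyl 2-[(2R,3S,4R)-6-bromo-2,3-dimethyl-5-oxo-4-[(triisopropylsilyl)oxy]hexyl]propanedioate | COC(=O)C(C(=O)OC)C[C@@H](C)[C@H](C)[C@@H](O[Si](C(C)C)(C(C)C)C(C)C)C(=O)CBr | intermediate
14 | dimethyl (4R,5S,6R)-5,6-dimethyl-3-oxo-4-[(triisopropylsilyl)oxy]cycloheptane-1,1-dicarboxylate | COC(=O)C1(C(=O)OC)C[C@@H](C)[C@H](C)[C@@H](O[Si](C(C)C)(C(C)C)C(C)C)C(=O)C1 | intermediate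
15 | potassium enolate of 14 (enolate double bond between the ketone carbon and the ring CH next to the diester carbon) | COC(=O)C1(C(=O)OC)C[C@@H](C)[C@H](C)[C@@H](O[Si](C(C)C)(C(C)C)C(C)C)C([O-])=C1.[K+] | intermediate (not isolated)
16 | dimethyl (4R,5S,6R)-5,6-dimethyl-3-{[(trifluoromethyl)sulfonyl]oxy}-4-[(triisopropylsilyl)oxy]cyclohept-2-ene-1,1-dicarboxylate | COC(=O)C1(C(=O)OC)C[C@@H](C)[C@H](C)[C@@H](O[Si](C(C)C)(C(C)C)C(C)C)C(OS(=O)(=O)C(F)(F)F)=C1 | intermediate
17 | dimethyl (4R,5S,6R)-5,6-dimethyl-4-[(triisopropylsilyl)oxy]-3-(trimethylstannyl)cyclohept-2-ene-1,1-dicarboxylate | COC(=O)C1(C(=O)OC)C[C@@H](C)[C@H](C)[C@@H](O[Si](C(C)C)(C(C)C)C(C)C)C(=C1)[Sn](C)(C)C | intermediate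
18 | dimethyl squarate (3,4-dimethoxycyclobut-3-ene-1,2-dione) | COC1=C(OC)C(=O)C1=O | starting material
19 | 4-hydroxy-2,3-dimethoxycyclobut-2-en-1-one (racemic) | COC1=C(OC)C(O)C1=O | intermediate
20 | 4-chloro-2,3-dimethoxycyclobut-2-en-1-one (racemic) | COC1=C(OC)C(Cl)C1=O | intermediate
21 | dimethyl (4R,5S,6R)-3-(2,3-dimethoxy-4-oxocyclobut-2-en-1-yl)-5,6-dimethyl-4-[(triisopropylsilyl)oxy]cyclohept-2-ene-1,1-dicarboxylate (both configurations at the cyclobutenyl CH) | COC(=O)C1(C(=O)OC)C[C@@H](C)[C@H](C)[C@@H](O[Si](C(C)C)(C(C)C)C(C)C)C(=C1)C2C(=O)C(OC)=C2OC | intermediate (not isolated)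
22 | dimethyl (4R,5S,6R)-3-[(1E)-2,3-dimethoxy-4-oxobuta-1,3-dien-1-yl]-5,6-dimethyl-4-[(triisopropylsilyl)oxy]cyclohept-2-ene-1,1-dicarboxylate (dienylketene; ring alkene and ketene cis across the central alkene) | COC(=O)C1(C(=O)OC)C[C@@H](C)[C@H](C)[C@@H](O[Si](C(C)C)(C(C)C)C(C)C)C(=C1)/C=C(OC)\C(OC)=C=O | intermediate (not isolated)
23 | dimethyl (7R,8S,9R)-2,3-dimethoxy-7,8-dimethyl-4-oxo-9-[(triisopropylsilyl)oxy]-4,4a,6,7,8,9-hexahydro-5H-benzo[7]annulene-5,5-dicarboxylate (keto tautomer of 24; either configuration at C4a) | COC(=O)C2(C(=O)OC)C[C@@H](C)[C@H](C)[C@@H](O[Si](C(C)C)(C(C)C)C(C)C)C1=CC(OC)=C(OC)C(=O)C12 | intermediate (not isolated)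
24 | dimethyl (7R,8S,9R)-4-hydroxy-2,3-dimethoxy-7,8-dimethyl-9-[(triisopropylsilyl)oxy]-6,7,8,9-tetrahydro-5H-benzo[7]annulene-5,5-dicarboxylate | COC(=O)C2(C(=O)OC)C[C@@H](C)[C@H](C)[C@@H](O[Si](C(C)C)(C(C)C)C(C)C)c1cc(OC)c(OC)c(O)c12 | intermediate
25 | dimethyl (7R,8S,9R)-2,3,4-trimethoxy-7,8-dimethyl-9-[(triisopropylsilyl)oxy]-6,7,8,9-tetrahydro-5H-benzo[7]annulene-5,5-dicarboxylate | COC(=O)C2(C(=O)OC)C[C@@H](C)[C@H](C)[C@@H](O[Si](C(C)C)(C(C)C)C(C)C)c1cc(OC)c(OC)c(OC)c12 | intermediate
26 | [(7R,8S,9R)-2,3,4-trimethoxy-7,8-dimethyl-9-[(triisopropylsilyl)oxy]-6,7,8,9-tetrahydro-5H-benzo[7]annulene-5,5-diyl]dimethanol | OCC2(CO)C[C@@H](C)[C@H](C)[C@@H](O[Si](C(C)C)(C(C)C)C(C)C)c1cc(OC)c(OC)c(OC)c12 | intermediate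
27 | (7R,8S,9R)-2,3,4-trimethoxy-7,8-dimethyl-9-[(triisopropylsilyl)oxy]-6,7,8,9-tetrahydro-5H-benzo[7]annulene-5,5-dicarbaldehyde | O=CC2(C=O)C[C@@H](C)[C@H](C)[C@@H](O[Si](C(C)C)(C(C)C)C(C)C)c1cc(OC)c(OC)c(OC)c12 | intermediate
28 | 1,3-dimethoxypropan-2-one | COCC(=O)COC | starting material
29 | (7R,8S,9R)-2,3,3',4,5'-pentamethoxy-7,8-dimethyl-9-[(triisopropylsilyl)oxy]-6,7,8,9-tetrahydrospiro[benzo[7]annulene-5,1'-cyclohexa[2,5]dien]-4'-one | COC1=CC2(C=C(OC)C1=O)C[C@@H](C)[C@H](C)[C@@H](O[Si](C(C)C)(C(C)C)C(C)C)c1cc(OC)c(OC)c(OC)c12 | intermediate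
30 | (7R,8S,9R)-9-hydroxy-2,3,3',4,5'-pentamethoxy-7,8-dimethyl-6,7,8,9-tetrahydrospiro[benzo[7]annulene-5,1'-cyclohexa[2,5]dien]-4'-one | COC1=CC2(C=C(OC)C1=O)C[C@@H](C)[C@H](C)[C@@H](O)c1cc(OC)c(OC)c(OC)c12 | intermediate
31 | (7R,8S,9R)-2,3,3',4,5'-pentamethoxy-7,8-dimethyl-4'-oxo-6,7,8,9-tetrahydrospiro[benzo[7]annulene-5,1'-cyclohexa[2,5]dien]-9-yl benzoate | COC1=CC2(C=C(OC)C1=O)C[C@@H](C)[C@H](C)[C@@H](OC(=O)c1ccccc1)c1cc(OC)c(OC)c(OC)c12 | target

## Step count and least certain steps

Total: 21 steps. Longest linear sequence: 19 steps (steps 1–12 and 15–21, from 1 to 31); steps 13 and 14 are a two-step branch to 20.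

**Step 19 (bears the label "Proposed new method:").** The most likely failure is loss of a formyl group by nucleophilic attack at the non-enolisable, neopentyl-type aldehyde (retro-Claisen-type deformylation). The second risk is stalling after the first condensation, when dehydration precedes the second aldol addition and the resulting alkene has the geometry that cannot close. Both follow from the crowding at C5, flanked by the ortho-methoxylated arene. Fallback with known chemistry, from 27 back to 29:
- 28 is converted with TMSCl, Et3N and NaI into its trimethylsilyl enol ether, (Z)-[(1,3-dimethoxyprop-1-en-2-yl)oxy]trimethylsilane F1.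
- A Mukaiyama aldol addition of F1 to 27 (BF3·OEt2, CH2Cl2, −78 °C) should give the mono-aldol adduct, the 5-(1-hydroxy-2,4-dimethoxy-3-oxobutyl)-5-carbaldehyde F2.
- Boron-mediated intramolecular aldol addition (Bu2BOTf, i-Pr2NEt, −78 → 0 °C) should close ring C at the sp3 stage to the spiro 2',6'-dihydroxy-3',5'-dimethoxycyclohexan-4'-one F3.
- MsCl and Et3N give the bis(methanesulfonate) F4, and DBU eliminates both sulfonates to return 29.
- No alkoxide base meets the free dialdehyde, and no alkene geometry is involved before ring closure.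

**Step 15 (key step).** The most likely failure is slow transmetalation of the α-branched alkenylstannane, whose tin-bearing carbon sits next to the bulky C9 silyl ether; protodestannylation and thermal decay of 20 would then compete. A second risk is lactonisation of the new phenol onto a neighbouring ester at 100 °C, which step 16 is designed to reverse. Fallback that brings ring A in as an arene and closes ring B onto it, from 4 back to 25:
- (3,4,5-Trimethoxyphenyl)magnesium bromide F5, made from 5-bromo-1,2,3-trimethoxybenzene and Mg, is added to 4 (THF, −78 °C, Felkin–Anh sense as in step 4) to give the carbinol (1R,2S,3S)-4-[(tert-butyldimethylsilyl)oxy]-2,3-dimethyl-1-(3,4,5-trimethoxyphenyl)butan-1-ol F6.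
- TIPSOTf and 2,6-lutidine give the bis-silyl ether F7; TBAF at 0 °C frees the primary alcohol F8; MsCl and Et3N give the methanesulfonate F9.
- Sodium dimethyl malonate (from 11, NaH, NaI, DMF) gives the alkylated malonate F10.
- N-Bromosuccinimide in MeCN brominates one of the two equivalent free ring positions next to the side chain to give the aryl bromide F11.
- Intramolecular palladium-catalysed α-arylation of the malonate (Pd(OAc)2, P(t-Bu)3, Cs2CO3, toluene, 100 °C) forms C5–C4a and returns 25.

**Step 10.** The most likely failures are intermolecular alkylation (oligomers) instead of seven-membered ring closure, addition of the malonate anion to the ketone followed by epoxide formation, and enolisation at C9 with loss of configuration. All arise because a medium ring must form next to a reactive carbonyl under basic conditions. Fallback that closes ring B at C5–C6 instead, from 8 back to 14: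
- N-Bromosuccinimide in THF/H2O converts 8 into the bromoketone (3R,4S,5S)-1-bromo-6-[(tert-butyldimethylsilyl)oxy]-4,5-dimethyl-3-[(triisopropylsilyl)oxy]hexan-2-one F12.
- Intermolecular alkylation of 11 (K2CO3, acetone) gives the keto malonate F13.
- HF·pyridine in THF/pyridine removes the primary silyl ether to give the hydroxy ketone F14, and I2, PPh3 and imidazole give the iodide F15.
- Cs2CO3 in MeCN at high dilution closes the ring by alkylation of the tertiary malonate carbon and returns 14.

**Step 4.** The most likely failure is poor facial selectivity, because a small, reactive organolithium discriminates only moderately between the faces of an α-methyl aldehyde. Fallback that replaces substrate control in C–C bond formation by reagent control in C=O reduction, from 7 (as the mixture of C9 epimers) back to 7: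
- Dess–Martin oxidation gives the enone (4S,5S)-6-[(tert-butyldimethylsilyl)oxy]-2-ethoxy-4,5-dimethylhex-1-en-3-one F16.
- Corey–Bakshi–Shibata reduction with the B-methyl oxazaborolidine [1-methyl-3,3-diphenyltetrahydro-1H,3H-pyrrolo[1,2-c][1,3,2]oxazaborole], as the single enantiomer selected to deliver 7, and catecholborane at −78 °C should give the 9R carbinol, with the alkoxyvinyl group playing the role of the larger, unsaturated substituent.

## Further compounds

F1 | step 19 | (Z)-[(1,3-dimethoxyprop-1-en-2-yl)oxy]trimethylsilane | CO/C=C(/COC)O[Si](C)(C)C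
F2 | step 19 | (7R,8S,9R)-5-(1-hydroxy-2,4-dimethoxy-3-oxobutyl)-2,3,4-trimethoxy-7,8-dimethyl-9-[(triisopropylsilyl)oxy]-6,7,8,9-tetrahydro-5H-benzo[7]annulene-5-carbaldehyde (mixture at C5 and the two new side-chain centres) | COCC(=O)C(OC)C(O)C2(C=O)C[C@@H](C)[C@H](C)[C@@H](O[Si](C(C)C)(C(C)C)C(C)C)c1cc(OC)c(OC)c(OC)c12
F3 | step 19 | (7R,8S,9R)-2',6'-dihydroxy-2,3,3',4,5'-pentamethoxy-7,8-dimethyl-9-[(triisopropylsilyl)oxy]-6,7,8,9-tetrahydrospiro[benzo[7]annulene-5,1'-cyclohexan]-4'-one (mixture at the four new ring C centres) | COC1C(O)C2(C(O)C(OC)C1=O)C[C@@H](C)[C@H](C)[C@@H](O[Si](C(C)C)(C(C)C)C(C)C)c1cc(OC)c(OC)c(OC)c12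
F4 | step 19 | bis(methanesulfonate) of F3 at the 2'- and 6'-hydroxyls | COC1C(OS(C)(=O)=O)C2(C(OS(C)(=O)=O)C(OC)C1=O)C[C@@H](C)[C@H](C)[C@@H](O[Si](C(C)C)(C(C)C)C(C)C)c1cc(OC)c(OC)c(OC)c12
F5 | step 15 | (3,4,5-trimethoxyphenyl)magnesium bromide | COc1cc([Mg]Br)cc(OC)c1OC
F6 | step 15 | (1R,2S,3S)-4-[(tert-butyldimethylsilyl)oxy]-2,3-dimethyl-1-(3,4,5-trimethoxyphenyl)butan-1-ol | CC(C)(C)[Si](C)(C)OC[C@@H](C)[C@H](C)[C@@H](O)c1cc(OC)c(OC)c(OC)c1
F7 | step 15 | tert-butyldimethyl{[(2S,3S,4R)-2,3-dimethyl-4-[(triisopropylsilyl)oxy]-4-(3,4,5-trimethoxyphenyl)butyl]oxy}silane | CC(C)(C)[Si](C)(C)OC[C@@H](C)[C@H](C)[C@@H](O[Si](C(C)C)(C(C)C)C(C)C)c1cc(OC)c(OC)c(OC)c1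
F8 | step 15 | (2S,3S,4R)-2,3-dimethyl-4-[(triisopropylsilyl)oxy]-4-(3,4,5-trimethoxyphenyl)butan-1-ol | OC[C@@H](C)[C@H](C)[C@@H](O[Si](C(C)C)(C(C)C)C(C)C)c1cc(OC)c(OC)c(OC)c1
F9 | step 15 | (2S,3S,4R)-2,3-dimethyl-4-[(triisopropylsilyl)oxy]-4-(3,4,5-trimethoxyphenyl)butyl methanesulfonate | CS(=O)(=O)OC[C@@H](C)[C@H](C)[C@@H](O[Si](C(C)C)(C(C)C)C(C)C)c1cc(OC)c(OC)c(OC)c1
F10 | step 15 | dimethyl 2-[(2R,3S,4R)-2,3-dimethyl-4-[(triisopropylsilyl)oxy]-4-(3,4,5-trimethoxyphenyl)butyl]propanedioate | COC(=O)C(C(=O)OC)C[C@@H](C)[C@H](C)[C@@H](O[Si](C(C)C)(C(C)C)C(C)C)c1cc(OC)c(OC)c(OC)c1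
F11 | step 15 | dimethyl 2-[(2R,3S,4R)-4-(2-bromo-3,4,5-trimethoxyphenyl)-2,3-dimethyl-4-[(triisopropylsilyl)oxy]butyl]propanedioate | COC(=O)C(C(=O)OC)C[C@@H](C)[C@H](C)[C@@H](O[Si](C(C)C)(C(C)C)C(C)C)c1cc(OC)c(OC)c(OC)c1Br
F12 | step 10 | (3R,4S,5S)-1-bromo-6-[(tert-butyldimethylsilyl)oxy]-4,5-dimethyl-3-[(triisopropylsilyl)oxy]hexan-2-one | CC(C)(C)[Si](C)(C)OC[C@@H](C)[C@H](C)[C@@H](O[Si](C(C)C)(C(C)C)C(C)C)C(=O)CBr
F13 | step 10 | dimethyl 2-[(3R,4S,5S)-6-[(tert-butyldimethylsilyl)oxy]-4,5-dimethyl-2-oxo-3-[(triisopropylsilyl)oxy]hexyl]propanedioate | CC(C)(C)[Si](C)(C)OC[C@@H](C)[C@H](C)[C@@H](O[Si](C(C)C)(C(C)C)C(C)C)C(=O)CC(C(=O)OC)C(=O)OC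
F14 | step 10 | dimethyl 2-[(3R,4S,5S)-6-hydroxy-4,5-dimethyl-2-oxo-3-[(triisopropylsilyl)oxy]hexyl]propanedioate | OC[C@@H](C)[C@H](C)[C@@H](O[Si](C(C)C)(C(C)C)C(C)C)C(=O)CC(C(=O)OC)C(=O)OC
F15 | step 10 | dimethyl 2-[(3R,4S,5S)-6-iodo-4,5-dimethyl-2-oxo-3-[(triisopropylsilyl)oxy]hexyl]propanedioate | IC[C@@H](C)[C@H](C)[C@@H](O[Si](C(C)C)(C(C)C)C(C)C)C(=O)CC(C(=O)OC)C(=O)OC
F16 | step 4 | (4S,5S)-6-[(tert-butyldimethylsilyl)oxy]-2-ethoxy-4,5-dimethylhex-1-en-3-one | CC(C)(C)[Si](C)(C)OC[C@@H](C)[C@H](C)C(=O)C(=C)OCC
A1 | alternative 1 | (8S,9S)-9-hydroxy-2,3,3',4,5'-pentamethoxy-8-methyl-7-methylidene-6,7,8,9-tetrahydrospiro[benzo[7]annulene-5,1'-cyclohexa[2,5]dien]-4'-one | COC1=CC2(C=C(OC)C1=O)CC(=C)[C@H](C)[C@H](O)c1cc(OC)c(OC)c(OC)c12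
A2 | alternative 1 | 4'-hydroxy-3',4,5,5',6-pentamethoxy-[1,1'-biphenyl]-2-carbaldehyde | O=Cc1cc(OC)c(OC)c(OC)c1-c1cc(OC)c(O)c(OC)c1
A3 | alternative 1 | methyl (2Z)-2-[(4,4,5,5-tetramethyl-1,3,2-dioxaborolan-2-yl)methyl]but-2-en-1-yl carbonate | C/C=C(\COC(=O)OC)CB1OC(C)(C)C(C)(C)O1
A4 | alternative 2 | dimethyl 2,3,4-trimethoxy-7,8-dimethyl-9-oxo-6,9-dihydro-5H-benzo[7]annulene-5,5-dicarboxylate | COC(=O)C2(C(=O)OC)CC(C)=C(C)C(=O)c1cc(OC)c(OC)c(OC)c12
A5 | alternative 2 | dimethyl 5,6,7-trimethoxy-3-oxo-2,3-dihydro-1H-indene-1,1-dicarboxylate | COC(=O)C1(C(=O)OC)CC(=O)c2cc(OC)c(OC)c(OC)c12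
A6 | alternative 2 | but-2-yne | CC#CC
A7 | alternative 3 | (7R,8S)-2,3,3',4,5'-pentamethoxy-7,8-dimethyl-7,8-dihydrospiro[benzo[7]annulene-5,1'-cyclohexa[2,5]diene]-4',9(6H)-dione | COC1=CC2(C=C(OC)C1=O)C[C@@H](C)[C@H](C)C(=O)c1cc(OC)c(OC)c(OC)c12
A8 | alternative 3 | 2-{3,5-dimethoxy-1-[(2E)-2-methylbut-2-en-1-yl]-4-oxocyclohexa-2,5-dien-1-yl}-3,4,5-trimethoxybenzaldehyde | COC1=CC(C/C(C)=C/C)(C=C(OC)C1=O)c1c(C=O)cc(OC)c(OC)c1OC
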